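Ring B of the target places C8 (tertiary carbinol bearing CH3) 1,4 across from the fusion carbon C5, the 2,5-pattern of a 2-methylfuran. C9 and C10 carry what an E-trisubstituted enal carries. Everything therefore rests on disconnecting C5–C10 and C8–C9. One enantioselective intramolecular furan Diels–Alder reaction closes rings A and B and sets C5, C8, C9 and C10. It also stores the later 8α-hydroxyl oxygen as a 5α,8α bridge. Its precursor is an achiral open-chain compound: a 2-methylfuran tied through C4(CH3)2–C3–C2–C1 to the β-carbon of an (E)-3-methyl-2-enal. Afterwards the bridge is opened, C5–C7 are functionalised from the α face, and the dienyl chain is coupled at C11.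

Key step: step 5

Assumption 1: the route is written for the enantiomer of the oxazaborolidinium catalyst whose shielding of one enal face leads to the 10β-methyl series, following its usual formyl C–H···O binding model. The two enantiomers are equally available.
Assumption 2: but-1-en-3-yne is used as its commercial solution. α/β descriptors refer to the normal drimane/labdane drawing (10-CH3 = β).

Step 1
Reactants: 1 2-methylfuran; 2 5-bromo-2-methylpent-2-ene
Product: 3 2-(5-bromo-2-methylpentan-2-yl)-5-methylfuran
Conditions: Bi(OTf)3 (5 mol %), 1 (4 equiv), MeNO2, 0 °C → rt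
Reagents that add atoms: none
Why: Friedel–Crafts hydroalkylation: the strongly acidic metal triflate system protonates the trisubstituted alkene of 2 to its tertiary cation, which the only free α-position of the furan (used in excess) captures to build the C4 quaternary carbon, while a terminal bromide, unlike a carbonyl group, neither condenses with the furan nor traps the cation irreversibly.

Step 2
Reactants: 3 2-(5-bromo-2-methylpentan-2-yl)-5-methylfuran; 4 ethyl but-2-ynoate
Product: 8 ethyl (2E)-3,7-dimethyl-7-(5-methylfuran-2-yl)oct-2-enoate, via Grignard reagent 5 (not isolated), via alkylcopper 6 (not isolated), via alkenylcopper 7 (not isolated)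
Conditions: Mg, THF, rt; CuBr·SMe2 (1 equiv), −40 °C; 4, −78 °C; aq NH4Cl at −78 °C
Reagents that add atoms: none
Why: Syn-carbocupration (conjugate addition of an organocopper to an ynoate): alkyl and copper add to the same side of 4 and cold protonation of 7 retains that geometry, so the chain should end up trans to the ester and the E-alkene that later encodes the C9/C10 relationship is made stereospecifically instead of by a poorly selective ketone olefination.

Step 3
Reactants: 8 ethyl (2E)-3,7-dimethyl-7-(5-methylfuran-2-yl)oct-2-enoate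
Product: 9 (2E)-3,7-dimethyl-7-(5-methylfuran-2-yl)oct-2-en-1-ol
Conditions: DIBAL-H (2.2 equiv), CH2Cl2, −78 °C; aq Rochelle salt
Reagents that add atoms: none
Why: 1,2-Reduction of a conjugated ester by DIBAL-H stops at the allylic alcohol and touches neither the furan nor the alkene geometry.

Step 4
Reactants: 9 (2E)-3,7-dimethyl-7-(5-methylfuran-2-yl)oct-2-en-1-ol
Product: 10 (2E)-3,7-dimethyl-7-(5-methylfuran-2-yl)oct-2-enal
Conditions: MnO2, CH2Cl2, rt
Reagents that add atoms: none
Why: Heterogeneous MnO2 oxidation is selective for the allylic alcohol, neutral enough for the furan, and is not expected to scramble the E-geometry.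

Step 5
Reactants: 10 (2E)-3,7-dimethyl-7-(5-methylfuran-2-yl)oct-2-enal
Product: 12 5α,8α-epoxydrim-6-en-11-ol, via oxygen-bridged aldehyde 11 (not isolated)
Conditions: diphenylprolinol-derived B-(o-tolyl)oxazaborolidine + Tf2NH (each 20–50 mol %; catalyst enantiomer chosen to give 11), CH2Cl2, −78 → −40 °C; then DIBAL-H (3 equiv), −78 °C; aq Rochelle salt
Reagents that add atoms: none
Why: Proposed new method: the cationic boron binds the formyl oxygen and lowers the enal LUMO, so the electron-rich 2,5-dialkylfuran of 10 adds across C9=C10 in a normal-demand, probably asynchronous [4+2] in which C5–C10 (attack on the enal β-carbon) leads C8–C9; the closest known types are aluminium-Lewis-acid-promoted intramolecular furan Diels–Alder reactions with four-atom tethers and intermolecular furan cycloadditions under cationic oxazaborolidine catalysis, whose combination on a β,β-disubstituted enal has not been shown. Ring B closes as the new cyclohexene of the cycloaddition (C5–C6=C7–C8–C9–C10, spanned by the former furan oxygen) and ring A as the six-membered tether ring (C4–C3–C2–C1 linking C5 to C10, type-1 intramolecular mode) the moment C5–C10 forms. C5 and C8 are tied to one another by the oxygen bridge (suprafacial use of the furan), C9 and C10 keep the cis relation of C11 and the C10 methyl held by the E-alkene (suprafacial use of the dienophile), and the short tether should lie exo, syn to the bridge, which places C11 and the methyl endo, i.e. 8α-O/9β-C11/10β-CH3. The absolute sense rests solely on the catalyst, whose aryl group covers one face of the bound s-trans enal. The step needs cycloaddition rather than Friedel–Crafts conjugate addition, which is secured by both furan α-positions being blocked, and a folded reactive conformer, which the C4 gem-dimethyl group favours. Because the crowded adduct 11 can revert or epimerise at C9, it is reduced in the cold flask by DIBAL-H, and any enal left over returns as alcohol 9 for recycling.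

Step 6
Reactants: 12 5α,8α-epoxydrim-6-en-11-ol
Product: 13 11-(4-methoxybenzyloxy)-5α,8α-epoxydrim-6-ene
Conditions: NaH, PMBCl, TBAI (cat.), DMF, 0 °C → rt
Reagents that add atoms: 4-methoxybenzyl chloride, COc1ccc(CCl)cc1
Why: Williamson etherification of the primary alkoxide leaves the base-stable oxanorbornene intact, and PMB is chosen because it tolerates boranes, base, hydride and silyl triflate and can later be removed oxidatively beside silyl ethers.

Step 7
Reactants: 13 11-(4-methoxybenzyloxy)-5α,8α-epoxydrim-6-ene
Product: 15 11-(4-methoxybenzyloxy)-5α,8α-epoxydriman-7α-ol, via B-alkyl-9-BBN adduct 14 (not isolated)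
Conditions: 9-BBN, THF, 0 °C → rt; H2O2, aq NaOH, 0 °C
Reagents that add atoms: hydrogen peroxide, OO
Why: Brown hydroboration–oxidation: the strained C6=C7 bond reacts from its exo (α, bridge-side) face because C11 and the C10 methyl cover the endo face, and the bulky borane should place boron on C7, next to the methyl-bearing C8, rather than on C6 beside the C4 quaternary carbon; saturation also rules out cycloreversion, and the C7 centre is only provisional.

Step 8
Reactants: 15 11-(4-methoxybenzyloxy)-5α,8α-epoxydriman-7α-ol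
Product: 16 11-(4-methoxybenzyloxy)-5α,8α-epoxydriman-7-one
Conditions: TPAP (5 mol %), NMO, 4 Å MS, CH2Cl2, rt
Reagents that add atoms: none
Why: Ley–Griffith oxidation of the secondary alcohol under neutral conditions leaves the PMB ether and the oxygen bridge intact and erases the provisional C7 centre.

Step 9
Reactants: 16 11-(4-methoxybenzyloxy)-5α,8α-epoxydriman-7-one
Product: 17 8α-hydroxy-11-(4-methoxybenzyloxy)drim-5-en-7-one
Conditions: LiHMDS (1.2 equiv), THF, −78 → 0 °C; aq NH4Cl
Reagents that add atoms: none
Why: E1cB β-elimination: C6 is the only enolisable position, its enolate expels the C5–O bond with release of bicyclic strain, the oxygen stays on C8 with its configuration untouched (8α-OH), and conjugation of the new enone disfavours an α-ketol shift.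

Step 10
Reactants: 17 8α-hydroxy-11-(4-methoxybenzyloxy)drim-5-en-7-one
Product: 18 11-(4-methoxybenzyloxy)drim-5-ene-7β,8α-diol
Conditions: NaBH4, CeCl3·7H2O, MeOH, −78 → −20 °C
Reagents that add atoms: none
Why: Luche 1,2-reduction: hydride should attack C7 from the α face, anti to the axial 8β-methyl group and on the side of the 8α-hydroxyl, giving the pseudo-equatorial 7β-alcohol as is usual for Δ5-7-ketones.

Step 11
Reactants: 18 11-(4-methoxybenzyloxy)drim-5-ene-7β,8α-diol
Product: 19 11-(4-methoxybenzyloxy)-7β,8α-bis(triethylsilyloxy)drim-5-ene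
Conditions: TESOTf (3 equiv), 2,6-lutidine, CH2Cl2, 0 °C → rt
Reagents that add atoms: triethylsilyl trifluoromethanesulfonate, CC[Si](CC)(CC)OS(=O)(=O)C(F)(F)F
Why: Silyl triflate silylation caps the secondary allylic and the tertiary hydroxyl in one operation, so that only O6 will be free after the next step and no acidic proton remains for the organozinc stage.

Step 12
Reactants: 19 11-(4-methoxybenzyloxy)-7β,8α-bis(triethylsilyloxy)drim-5-ene
Product: 21 11-(4-methoxybenzyloxy)-7β,8α-bis(triethylsilyloxy)-5α-driman-6α-ol, via alkylborane 20 (not isolated)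
Conditions: BH3·THF, THF, 0 → 40 °C; NaBO3·4H2O, THF–H2O, rt
Reagents that add atoms: sodium perborate (crystal water omitted), [Na+].[Na+].O[B-]1(O)OO[B-](O)(O)OO1
Why: Brown hydroboration–oxidation: boron goes to C6 (less substituted and adjacent to the C7–O bond) and the syn addition occurs on the α face, opposite the three axial β-methyl groups (on C4, C8, C10) and the 7β-silyloxy group, which sets 5α-H (trans-decalin) and, after retentive oxidation under mild perborate conditions, 6α-OH.

Step 13
Reactants: 21 11-(4-methoxybenzyloxy)-7β,8α-bis(triethylsilyloxy)-5α-driman-6α-ol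
Product: 22 7β,8α-bis(triethylsilyloxy)drimane-6α,11-diol
Conditions: DDQ, CH2Cl2–pH 7 buffer, 0 °C
Reagents that add atoms: none
Why: Oxidative PMB cleavage by DDQ (hydride abstraction, then hydrolysis of the oxocarbenium ion) is orthogonal to TES ethers and unactivated alcohols, and no alkene is present at this stage.

Step 14
Reactants: 22 7β,8α-bis(triethylsilyloxy)drimane-6α,11-diol
Product: 23 11-iodo-7β,8α-bis(triethylsilyloxy)driman-6α-ol
Conditions: I2, PPh3, imidazole, toluene, rt
Reagents that add atoms: iodine, II
Why: Appel-type iodination: only the primary C11 alkoxyphosphonium salt can be displaced, since SN2 at C6 would need attack from the β face under two axial methyl groups, so the 6α-hydroxyl should be returned unchanged; iodination before acylation also keeps the angelate away from I2 and PPh3.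

Step 15
Reactants: 23 11-iodo-7β,8α-bis(triethylsilyloxy)driman-6α-ol; 24 angelic acid
Product: 26 11-iodo-7β,8α-bis(triethylsilyloxy)driman-6α-yl angelate, via mixed anhydride 25 (not isolated)
Conditions: 24, 2,4,6-Cl3C6H2COCl, Et3N, toluene, rt; filter; then 23, 80 °C
Reagents that add atoms: none
Why: Yamaguchi-type mixed-anhydride esterification run without a nucleophilic catalyst: the alcohol attacks the unhindered angeloyl carbonyl of 25, and the absence of DMAP-type addition–elimination should keep the Z-alkene from isomerising to the tiglate.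

Step 16
Reactants: 27 but-1-en-3-yne
Product: 29 (1E)-1-iodo-2-methylbuta-1,3-diene, via dienylalane 28 (not isolated)
Conditions: Me3Al, Cp2ZrCl2 (20 mol %), CH2Cl2, 0 °C → rt; then I2, THF, −30 °C
Reagents that add atoms: trimethylaluminium, C[Al](C)C; iodine, II
Why: Zirconium-catalysed carboalumination (Negishi) adds CH3 and Al syn across the alkyne with aluminium at the terminus and leaves the vinyl group alone, and iodinolysis proceeds with retention, fixing the E-geometry of the future C12=C13 bond.

Step 17
Reactants: 26 11-iodo-7β,8α-bis(triethylsilyloxy)driman-6α-yl angelate; 29 (1E)-1-iodo-2-methylbuta-1,3-diene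
Product: 31 6α-angeloyloxy-7β,8α-bis(triethylsilyloxy)labda-12E,14-diene, via alkylzinc iodide 30 (not isolated)
Conditions: Zn dust, LiCl, THF, 40 °C; then 29 (1.5 equiv), PdCl2(dppf) (5 mol %), THF, rt
Reagents that add atoms: none
Why: Direct zinc insertion (tolerant of ester and silyl ethers) followed by Negishi sp3–sp2 coupling: oxidative addition occurs at the unhindered dienyl iodide with retention of geometry, so the congested C11 only has to transmetalate, and the bidentate ligand curbs β-hydride loss from C9.

Step 18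
Reactants: 31 6α-angeloyloxy-7β,8α-bis(triethylsilyloxy)labda-12E,14-diene
Product: 32 6α-angeloyloxylabda-12E,14-diene-7β,8α-diol (CNP0189082.1)
Conditions: HF·pyridine, pyridine, THF, 0 °C → rt
Reagents that add atoms: none
Why: Fluoride-mediated desilylation under buffered, mildly acidic conditions removes both TES groups without forming the alkoxide that would invite O6→O7 acyl migration or angelate isomerisation, and the pyridine-buffered reagent should not protonate the diene.

Compound list
1 | 2-methylfuran | Cc1ccco1 | starting material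
2 | 5-bromo-2-methylpent-2-ene | CC(C)=CCCBr | starting material
3 | 2-(5-bromo-2-methylpentan-2-yl)-5-methylfuran | Cc1ccc(o1)C(C)(C)CCCBr | intermediate
4 | ethyl but-2-ynoate | CC#CC(=O)OCC | starting material
5 | [4-methyl-4-(5-methylfuran-2-yl)pentyl]magnesium bromide | Cc1ccc(o1)C(C)(C)CCC[Mg]Br | intermediate (not isolated)
6 | [4-methyl-4-(5-methylfuran-2-yl)pentyl]copper | Cc1ccc(o1)C(C)(C)CCC[Cu] | intermediate (not isolated)
7 | ethyl 2-cuprio-3,7-dimethyl-7-(5-methylfuran-2-yl)oct-2-enoate, Cu cis to the long chain | Cc1ccc(o1)C(C)(C)CCC/C(C)=C(\[Cu])C(=O)OCC | intermediate (not isolated)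
8 | ethyl (2E)-3,7-dimethyl-7-(5-methylfuran-2-yl)oct-2-enoate | Cc1ccc(o1)C(C)(C)CCC/C(C)=C/C(=O)OCC | intermediate
9 | (2E)-3,7-dimethyl-7-(5-methylfuran-2-yl)oct-2-en-1-ol | Cc1ccc(o1)C(C)(C)CCC/C(C)=C/CO | intermediate
10 | (2E)-3,7-dimethyl-7-(5-methylfuran-2-yl)oct-2-enal | Cc1ccc(o1)C(C)(C)CCC/C(C)=C/C=O | intermediate
11 | 5α,8α-epoxydrim-6-en-11-al (9β-CHO, 10β-CH3, oxygen-bridged tricycle) | O=C[C@H]1[C@@]3(C)C=C[C@@]2(O3)C(C)(C)CCC[C@@]21C | intermediate (not isolated)
12 | 5α,8α-epoxydrim-6-en-11-ol | OC[C@H]1[C@@]3(C)C=C[C@@]2(O3)C(C)(C)CCC[C@@]21C | intermediate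
13 | 11-(4-methoxybenzyloxy)-5α,8α-epoxydrim-6-ene | COc1ccc(COC[C@H]2[C@@]4(C)C=C[C@@]3(O4)C(C)(C)CCC[C@@]32C)cc1 | intermediate
14 | 7α-(9-borabicyclo[3.3.1]nonan-9-yl)-11-(4-methoxybenzyloxy)-5α,8α-epoxydrimane | COc1ccc(COC[C@H]2[C@@]4(C)[C@H](B5C6CCCC5CCC6)C[C@@]3(O4)C(C)(C)CCC[C@@]32C)cc1 | intermediate (not isolated)
15 | 11-(4-methoxybenzyloxy)-5α,8α-epoxydriman-7α-ol | COc1ccc(COC[C@H]2[C@@]4(C)[C@H](O)C[C@@]3(O4)C(C)(C)CCC[C@@]32C)cc1 | intermediate
16 | 11-(4-methoxybenzyloxy)-5α,8α-epoxydriman-7-one | COc1ccc(COC[C@H]2[C@@]4(C)C(=O)C[C@@]3(O4)C(C)(C)CCC[C@@]32C)cc1 | intermediate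
17 | 8α-hydroxy-11-(4-methoxybenzyloxy)drim-5-en-7-one | COc1ccc(COC[C@H]2[C@](C)(O)C(=O)C=C3C(C)(C)CCC[C@@]32C)cc1 | intermediate
18 | 11-(4-methoxybenzyloxy)drim-5-ene-7β,8α-diol | COc1ccc(COC[C@H]2[C@](C)(O)[C@@H](O)C=C3C(C)(C)CCC[C@@]32C)cc1 | intermediate
19 | 11-(4-methoxybenzyloxy)-7β,8α-bis(triethylsilyloxy)drim-5-ene | COc1ccc(COC[C@H]2[C@](C)(O[Si](CC)(CC)CC)[C@@H](O[Si](CC)(CC)CC)C=C3C(C)(C)CCC[C@@]32C)cc1 | intermediate
20 | 6α-boranyl-11-(4-methoxybenzyloxy)-7β,8α-bis(triethylsilyloxy)-5α-drimane | COc1ccc(COC[C@H]2[C@](C)(O[Si](CC)(CC)CC)[C@@H](O[Si](CC)(CC)CC)[C@H](B)[C@H]3C(C)(C)CCC[C@@]32C)cc1 | intermediate (not isolated)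
21 | 11-(4-methoxybenzyloxy)-7β,8α-bis(triethylsilyloxy)-5α-driman-6α-ol | COc1ccc(COC[C@H]2[C@](C)(O[Si](CC)(CC)CC)[C@@H](O[Si](CC)(CC)CC)[C@H](O)[C@H]3C(C)(C)CCC[C@@]32C)cc1 | intermediate
22 | 7β,8α-bis(triethylsilyloxy)drimane-6α,11-diol | OC[C@H]1[C@](C)(O[Si](CC)(CC)CC)[C@@H](O[Si](CC)(CC)CC)[C@H](O)[C@H]2C(C)(C)CCC[C@@]21C | intermediate
23 | 11-iodo-7β,8α-bis(triethylsilyloxy)driman-6α-ol | IC[C@H]1[C@](C)(O[Si](CC)(CC)CC)[C@@H](O[Si](CC)(CC)CC)[C@H](O)[C@H]2C(C)(C)CCC[C@@]21C | intermediate
24 | angelic acid, (2Z)-2-methylbut-2-enoic acid | C/C=C(/C)C(=O)O | starting material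
25 | angelic 2,4,6-trichlorobenzoic anhydride | C/C=C(/C)C(=O)OC(=O)c1c(Cl)cc(Cl)cc1Cl | intermediate (not isolated)
26 | 11-iodo-7β,8α-bis(triethylsilyloxy)driman-6α-yl angelate | IC[C@H]1[C@](C)(O[Si](CC)(CC)CC)[C@@H](O[Si](CC)(CC)CC)[C@H](OC(=O)/C(C)=C\C)[C@H]2C(C)(C)CCC[C@@]21C | intermediate
27 | but-1-en-3-yne | C=CC#C | starting material
28 | dimethyl[(1E)-2-methylbuta-1,3-dienyl]alane | C=C/C(C)=C/[Al](C)C | intermediate (not isolated)
29 | (1E)-1-iodo-2-methylbuta-1,3-diene | C=C/C(C)=C/I | intermediate
30 | [6α-angeloyloxy-7β,8α-bis(triethylsilyloxy)driman-11-yl]zinc iodide | I[Zn]C[C@H]1[C@](C)(O[Si](CC)(CC)CC)[C@@H](O[Si](CC)(CC)CC)[C@H](OC(=O)/C(C)=C\C)[C@H]2C(C)(C)CCC[C@@]21C | intermediate (not isolated)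
31 | 6α-angeloyloxy-7β,8α-bis(triethylsilyloxy)labda-12E,14-diene | C=C/C(C)=C/C[C@H]1[C@](C)(O[Si](CC)(CC)CC)[C@@H](O[Si](CC)(CC)CC)[C@H](OC(=O)/C(C)=C\C)[C@H]2C(C)(C)CCC[C@@]21C | intermediate
32 | 6α-angeloyloxylabda-12E,14-diene-7β,8α-diol (CNP0189082.1) | C=C/C(C)=C/C[C@H]1[C@](C)(O)[C@@H](O)[C@H](OC(=O)/C(C)=C\C)[C@H]2C(C)(C)CCC[C@@]21C | target

Total step count: 18. Longest linear sequence: 17 (steps 1–15, 17, 18). Step 16 is a one-step side branch.

Steps most likely to fail

1. Step 5.
- What may go wrong: the cycloaddition assembles three contiguous fully substituted carbons (C4, C5, C10), so it may stall or revert. Turnover may be blocked because the adduct aldehyde binds boron more strongly than the enal does. Facial discrimination on an α-unsubstituted, β,β-disubstituted enal may also be weak.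
- Fallback (known chemistry), cycloaddition: setting out from 10, the reaction is run with a stoichiometric achiral aluminium Lewis acid (MeAlCl2, 1.1 equiv, CH2Cl2, −78 °C). This is the established way of driving four-atom-tethered furan cycloadditions, because complexation of the adduct carbonyl pulls the equilibrium.
- Fallback, resolution: the same cold DIBAL-H quench then gives 11 and 12 as racemates, that is, together with ent-5α,8α-epoxydrim-6-en-11-al F1 (not isolated) and ent-5α,8α-epoxydrim-6-en-11-ol F2. Esterification with (S)-O-methylmandelic acid (DCC, DMAP, CH2Cl2) gives 5α,8α-epoxydrim-6-en-11-yl (S)-O-methylmandelate F3 and ent-5α,8α-epoxydrim-6-en-11-yl (S)-O-methylmandelate F4. These are separated by chromatography or crystallisation.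
- Return: saponification of F3 (LiOH, THF–H2O) rejoins the route at 12.

2. Step 17.
- What may go wrong: zinc insertion at the congested C11 may be slow and accompanied by protodemetalation. Transmetalation to palladium may lag behind homocoupling of the dienyl iodide. β-Hydride loss from C9 may compete with reductive elimination.
- Fallback: the diene is built by carbonyl olefination instead of cross-coupling. Setting out from 26, tin-hydride-mediated radical formylation (Bu3SnH, AIBN, CO 80 atm, benzene, 80 °C) engages C11 as a sterically undemanding radical. It gives 6α-angeloyloxy-7β,8α-bis(triethylsilyloxy)-13,14,15,16-tetranorlabdan-12-al F5.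
- A Wittig reaction with 2-(triphenylphosphoranylidene)propanal (toluene, 90 °C) gives (12E)-6α-angeloyloxy-7β,8α-bis(triethylsilyloxy)-15-norlabd-12-en-14-al F6.
- Return: Wittig methylenation of F6 (Ph3P=CH2, THF, −78 → 0 °C) rejoins the route at 31.

3. Step 12.
- What may go wrong: borane addition may be too slow at the trisubstituted C5=C6 bond, which is wedged between two quaternary carbons. Facial selectivity may erode, or the β-silyloxyborane may eliminate on heating.
- Fallback: hydrogen is placed on C5 first and the more reactive enol ether is hydroborated. Setting out from 17, the enone is hydrogenated from the α face (H2, Pd/C, EtOAc, pyridine additive to spare the PMB ether). This gives 8α-hydroxy-11-(4-methoxybenzyloxy)-5α-driman-7-one F7.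
- TESOTf/Et3N (CH2Cl2, 0 °C) then forms the enol ether and caps O8, giving 11-(4-methoxybenzyloxy)-7,8α-bis(triethylsilyloxy)-5α-drim-6-ene F8.
- Return: α-face hydroboration of this silyl enol ether (BH3·THF) puts boron on C6 and hydrogen on C7. That is alkylborane 20, and perborate oxidation rejoins the route at 21.

Further compounds
F1 | step 5 | ent-5α,8α-epoxydrim-6-en-11-al | O=C[C@@H]1[C@]3(C)C=C[C@]2(O3)C(C)(C)CCC[C@]21C
F2 | step 5 | ent-5α,8α-epoxydrim-6-en-11-ol | OC[C@@H]1[C@]3(C)C=C[C@]2(O3)C(C)(C)CCC[C@]21C
F3 | step 5 | 5α,8α-epoxydrim-6-en-11-yl (S)-O-methylmandelate | CO[C@H](C(=O)OC[C@H]1[C@@]3(C)C=C[C@@]2(O3)C(C)(C)CCC[C@@]21C)c1ccccc1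
F4 | step 5 | ent-5α,8α-epoxydrim-6-en-11-yl (S)-O-methylmandelate | CO[C@H](C(=O)OC[C@@H]1[C@]3(C)C=C[C@]2(O3)C(C)(C)CCC[C@]21C)c1ccccc1
F5 | step 17 | 6α-angeloyloxy-7β,8α-bis(triethylsilyloxy)-13,14,15,16-tetranorlabdan-12-al | O=CC[C@H]1[C@](C)(O[Si](CC)(CC)CC)[C@@H](O[Si](CC)(CC)CC)[C@H](OC(=O)/C(C)=C\C)[C@H]2C(C)(C)CCC[C@@]21C
F6 | step 17 | (12E)-6α-angeloyloxy-7β,8α-bis(triethylsilyloxy)-15-norlabd-12-en-14-al | O=C/C(C)=C/C[C@H]1[C@](C)(O[Si](CC)(CC)CC)[C@@H](O[Si](CC)(CC)CC)[C@H](OC(=O)/C(C)=C\C)[C@H]2C(C)(C)CCC[C@@]21C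
F7 | step 12 | 8α-hydroxy-11-(4-methoxybenzyloxy)-5α-driman-7-one | COc1ccc(COC[C@H]2[C@](C)(O)C(=O)C[C@H]3C(C)(C)CCC[C@@]32C)cc1
F8 | step 12 | 11-(4-methoxybenzyloxy)-7,8α-bis(triethylsilyloxy)-5α-drim-6-ene | COc1ccc(COC[C@H]2[C@](C)(O[Si](CC)(CC)CC)C(O[Si](CC)(CC)CC)=C[C@H]3C(C)(C)CCC[C@@]32C)cc1
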